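The autumn readings of electrophile went from 80% at 10.0 s to 59% at 25.0 s, and the new flask differs from that run in its free base.

- autumn: electrophile 0.0020 M; free base 1 mM; protonated nucleophile 6 mM (fed, over 100 s); protic impurity 1 mM; run made earlier
- flask: electrophile 0.0020 M; free base 2.00 mM; protonated nucleophile 6.00 mM (fed, over 100 s); protic impurity 1.00 mM; time 2.0 min

autumn run (percent of the electrophile charged)

| time / s | electrophile / % | target / % |
|---|---|---|
| 10.0 | 80 | 8 |
| 15.0 | 73 | 13 |
| 20.0 | 66 | 15 |
| 25.0 | 59 | 9 |

(standard deviation of a reading: 1.5 percentage points)

- the numbers in the tables scatter by 1.5 percentage points (one standard deviation)
- the earlier runs do not show how much of nucleophile is bound; that part of a forecast is a guess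
- no earlier run changes the charge of free base; that part of a forecast is a guess
- a reading or a percentage of target counts all its forms, free or not

- part of the electrophile that has reacted at 2.0 min
- share of the unused nucleophile that is free and not bound as protonated nucleophile, at 2.0 min

I assumed that each nucleophile freed from the fed salt costs one free base, and that each coupling with electrophile sets one acid free, which costs another. That treats free base as the limiting reagent and gives the base ration, 50.0% for this flask: the share of the charged electrophile that the free base can carry through nucleophile at two base per electrophile.

I then took two extreme flasks. If free base set no limit and the pace between those two autumn readings held, the electrophile would be used by 67.1 s, less than the 2.0 min asked. If the ration were a hard stop, the flask would stand at 50.0% reacted. But the autumn ration was 25.0%, and the readings went to 41.0% lost, more than that. So I placed the flask between the extremes, towards the upper one, with little nucleophile free once past the ration.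

The forecast gave 88% (65% to 100%) reacted and 10% free (2% to 35%), saying “Most should therefore stay protonated”.

The flask gave 89.7% and 3.41%.

    electrophile + nucleophile → acid set free + target (k = 55.0 M⁻¹ s⁻¹)
    nucleophile + acid set free ⇌ protonated nucleophile, settled at all times (K = 41000 M⁻¹)
    acid set free + free base ⇌ salt of the base, settled at all times (K = 9.30 × 10⁶ M⁻¹)
    crystals ⇌ target, rate k4*(cs4 - [target]) while solid is left; crystals form when [target] > cs4 (solubility = 1.70 mM, k = 0.720 s⁻¹)
    electrophile + protic impurity → quenched substrate (k = 9.40 M⁻¹ s⁻¹)
    target → over-reaction product (k = 0.0640 s⁻¹)

At 2.0 min the flask had not come to rest: 10.3% of the electrophile stood, and target plus over-reaction product made 63.2%, more than the ration by 13 percentage points. A neighbour flask with 0.0034 M of free base had a ration of 85.0%; its 78.2% stayed less than that, and 10.7% of its unused nucleophile was free. Left for 20.0 min, the flask reached >99.9% reacted, with target at 0%, quenched substrate at 30.1% and over-reaction product at 69.9%.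

All runs were computed from invented constants; noise was put on by code.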